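Readings and results stem from a simulated flask for an exercise, noise included.

The pitfall in these runs is to read grey's level, lower than ochre's, as the work of its second nucleophile, when grey also holds twice the protic impurity of ochre.

all flasks: starting material 0.020 M
- ochre: first nucleophile 10 mM; second nucleophile 0.040 M; protic impurity 4 mM; temperature 20 °C; run made earlier
- teal: first nucleophile 10 mM; second nucleophile 0.060 M; protic impurity 4 mM; temperature 32 °C; run made earlier
- grey: first nucleophile 10 mM; second nucleophile 0.080 M; protic impurity 8 mM; temperature 20 °C; run made earlier
- south-west: first nucleophile 10.0 mM; second nucleophile 0.0800 M; protic impurity 4.00 mM; temperature 40 °C; time 2.5 min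
- north-west: first nucleophile 10.0 mM; second nucleophile 0.0800 M; protic impurity 4.00 mM; temperature 25 °C; time 2.5 min

ochre run (percent of the starting material charged)

| time / min | target / % |
|---|---|
| 1.33 | 16.7 |
| 2.50 | 24.2 |
| 4.00 | 28.5 |
| 5.00 | 29.6 |

teal run (percent of the starting material charged)

| time / s | target / % |
|---|---|
| 10.0 | 2.4 |
| 20.0 | 4.8 |
| 50.0 | 9.9 |
| 120 | 17.5 |

grey run (percent of the starting material charged)

| time / min | target / % |
|---|---|
| 1.33 | 11.2 |
| 2.50 | 14.2 |
| 4.00 | 17.4 |
| 5.00 | 17.0 |

(scatter of a reading: 0.5 percentage points)

- what was read earlier has a scatter of 0.5 percentage points, one standard deviation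

* the flask with the highest amount of target, in percent of the starting material charged ("all alike" if they lie within 1.5 percentage points) (south-west / north-west / all alike)
* final target, as a percentage of the starting material charged, in south-west
* final target, as a percentage of the starting material charged, in north-west

Grey has the same first and second nucleophile charges as both new flasks, so it is the run to read. Its last two readings differ by less than the scatter, so they read as about level, at 17.2%. My own assumption is that each impurity molecule spends one starting material, which leaves 60.0% of the charge in grey. That gives 28.7%, the capture share: the part of the unquenched starting material that ends as target, a selectivity read at 20 °C.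

The new flasks carry less impurity, so on the same assumption 80.0% of their charge stays unquenched, and my estimate of the end level is about 22.9%. But the time is short. Ochre had 81.8% of its last reading by 2.50 min, so my reckoning gives about 18.7% at ochre's pace. Teal is warmer than ochre but also holds more second nucleophile, and it reads 17.5% after 120 s where ochre reads 16.7% after 1.33 min. These two changes are not separated in the readings, but they show no gain from warmth, so I expect south-west no higher than north-west.

The forecast gives 16.5% for south-west, 17% for north-west and all alike, on the ground that “The temperature difference appears negligible”.

The flasks give 15.1% in south-west and 18.3% in north-west, so the answer is north-west.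

    starting material ⇌ intermediate (K = 0.00100, k = 0.0290 s⁻¹, Ea = 69.0 kJ mol⁻¹, ΔH = −73.0 kJ mol⁻¹)
    first nucleophile + intermediate → target (k = 530 M⁻¹ s⁻¹, Ea = 39.0 kJ mol⁻¹)
    second nucleophile + intermediate → other capture product (k = 130 M⁻¹ s⁻¹, Ea = 48.0 kJ mol⁻¹)
    starting material + protic impurity → quenched substrate (k = 6.70 M⁻¹ s⁻¹, Ea = 38.0 kJ mol⁻¹)
    (constants at 25 °C)

Of the captured material at 2.50 min, target makes up 27.5% in south-west and 30.2% in north-west, beside the 28.7% read from grey. The neighbouring flask is south-west with 0.0080 M of starting material. There, quenched substrate stands at 49.7% and starting material at 13%, so 37.7% has been captured. The capture share turns that into 10.8% of target, and the neighbouring flask holds 11.1%.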